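## Retrosynthetic overview

1. The last bond made is the biaryl bond between two identical tetralinols (ortho carbon of one, para carbon of the other). Both carbons are nucleophilic phenol carbons, so the para-carbon partner is inverted to a phenoxenium (vinylogous enolonium) equivalent on trivalent iodine and attacked directly by the other, with no halide, boronate or protecting group.
2. Each half, (1S,4R)-8-hydroxycalamenene, is cut through its phenol ring into (+)-menthone and a 3-methylbut-2-enoyl unit: enolate C-acylation, then intramolecular vinylogous aldol condensation with loss of water.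
3. All four stereocentres (two per half) come from (+)-menthol; none is formed or disturbed later.
4. Ring order: cyclohexane ring (chiral pool), then phenol ring (benzannulation), then biaryl bond.

Assumption: the SMILES defines four stereocentres but not the sense of the hindered biaryl axis, so the axis is left open and either rotamer, or their mixture, is taken as the target.

## Route

Step 1
Reactants: 1 (1S,2R,5S)-5-methyl-2-(propan-2-yl)cyclohexan-1-ol [(+)-menthol]
Product: 2 (2R,5S)-5-methyl-2-(propan-2-yl)cyclohexan-1-one [(+)-menthone]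
Conditions: NaOCl (1.2 equiv), 2,2,6,6-tetramethylpiperidin-1-oxyl (1 mol %), KBr (10 mol %), CH2Cl2/aq NaHCO3, 0 °C
Reagents that add atoms: none
Why: Oxoammonium-catalysed hypochlorite oxidation of the secondary alcohol (Anelli oxidation) at pH 9 and 0 °C is too mild to enolise the ketone, so the isopropyl centre (R) and the methyl centre (S) are carried over and only the carbinol centre is destroyed.

Step 2
Reactants: 2 (2R,5S)-5-methyl-2-(propan-2-yl)cyclohexan-1-one; 3 3-methylbut-2-enoyl chloride
Product: 5 (3S,6R)-3-methyl-2-(3-methylbut-2-enoyl)-6-(propan-2-yl)cyclohexan-1-one (enolised β-diketone; C2 not defined), via lithium enolate 4 (not isolated)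
Conditions: LiN(i-Pr)2 (2.0 equiv), 2 (2.0 equiv), THF, −78 °C; then 3 (1.0 equiv), −78 to −40 °C; aq NH4Cl (excess 2 recovered)
Reagents that add atoms: none
Why: Kinetic deprotonation by the hindered amide at −78 °C removes a proton only from the unsubstituted α-CH2, so the isopropyl-bearing α-stereocentre is never enolised, and the lithium enolate is C-acylated by the acid chloride (Claisen-type acylation) to a β-diketone whose acidic proton is taken up by the second equivalent of enolate; the new centre between the carbonyls is enolised and carries no stereochemical information.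

Step 3
Reactants: 5 (3S,6R)-3-methyl-2-(3-methylbut-2-enoyl)-6-(propan-2-yl)cyclohexan-1-one
Product: 7 (5R,8S)-3,8-dimethyl-5-(propan-2-yl)-5,6,7,8-tetrahydronaphthalen-1-ol [(1S,4R)-8-hydroxycalamenene; methyl and isopropyl trans], via aldol adduct 6 (not isolated)
Conditions: KOt-Bu (2.5 equiv), t-BuOH, 80 °C; then 1 M HCl
Reagents that add atoms: none
Why: Under equilibrating alkoxide conditions the γ-carbon of the side-chain dienolate adds to the ring carbonyl (intramolecular vinylogous aldol addition, six-membered closure) and aldol adduct 6 dehydrates and tautomerises irreversibly to the phenol (aldol condensation–aromatisation), which drains the reversible oxa-Michael side equilibrium; the two benzylic stereocentres are spectators.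

Step 4
Reactants: 7 (5R,8S)-3,8-dimethyl-5-(propan-2-yl)-5,6,7,8-tetrahydronaphthalen-1-ol (two molecules)
Product: 10 (5R,5'R,8S,8'S)-3,3',8,8'-tetramethyl-5,5'-di(propan-2-yl)-5,5',6,6',7,7',8,8'-octahydro[2,4'-binaphthalene]-1,1'-diol, via aryloxyiodane 8 (not isolated), via dienone 9 (not isolated)
Conditions: PhI(OAc)2 (0.5 equiv per 7, added over 2 h), (CF3)2CHOH/CH2Cl2 4:1, 4 Å molecular sieves, −20 to 0 °C
Reagents that add atoms: none
Why: Proposed new method: ligand exchange on trivalent iodine turns one molecule of 7 into aryloxyiodane 8, a phenoxenium (vinylogous enolonium) equivalent whose para carbon, normally nucleophilic, is the largest electrophilic site and is attacked in the non-nucleophilic, cation-stabilising fluoroalcohol by the free ortho carbon of a second molecule of 7 (para–para union would join two carbons that are both screened by a peri isopropyl-bearing carbon, and O-attack is suppressed by hydrogen bonding of the phenol oxygen to the solvent), after which dienone 9 tautomerises to the biaryl; half an equivalent of oxidant and slow addition keep unoxidised 7 in excess so that it, not acetate or product, traps the cation; the closest known reaction type is the PhI(OAc)2-mediated dehydrogenative para C–H arylation of phenols by electron-rich arenes in (CF3)2CHOH; no stereocentre is touched and the axis forms as the rotamer or rotamers favoured by the existing centres.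

## Compound list

1 | (1S,2R,5S)-5-methyl-2-(propan-2-yl)cyclohexan-1-ol, (+)-menthol | CC(C)[C@H]1CC[C@H](C)C[C@@H]1O | starting material
2 | (2R,5S)-5-methyl-2-(propan-2-yl)cyclohexan-1-one, (+)-menthone | CC(C)[C@H]1CC[C@H](C)CC1=O | intermediate
3 | 3-methylbut-2-enoyl chloride | CC(C)=CC(=O)Cl | starting material
4 | lithium (3S,6R)-3-methyl-6-(propan-2-yl)cyclohex-1-en-1-olate (kinetic enolate, not isolated) | CC(C)[C@H]1CC[C@H](C)C=C1O[Li] | intermediate
5 | (3S,6R)-3-methyl-2-(3-methylbut-2-enoyl)-6-(propan-2-yl)cyclohexan-1-one (enolised; C2 not defined) | CC(C)[C@H]1CC[C@H](C)C(C(=O)C=C(C)C)C1=O | intermediate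
6 | (5R,8S)-4a-hydroxy-3,8-dimethyl-5-(propan-2-yl)-4a,5,6,7,8,8a-hexahydronaphthalen-1(4H)-one (C4a and C8a not defined; not isolated) | CC(C)[C@H]1CC[C@H](C)C2C1(O)CC(C)=CC2=O | intermediate
7 | (5R,8S)-3,8-dimethyl-5-(propan-2-yl)-5,6,7,8-tetrahydronaphthalen-1-ol, (1S,4R)-8-hydroxycalamenene | Cc1cc2c(c(O)c1)[C@@H](C)CC[C@@H]2C(C)C | intermediate
8 | acetoxy(phenyl){[(5R,8S)-3,8-dimethyl-5-(propan-2-yl)-5,6,7,8-tetrahydronaphthalen-1-yl]oxy}iodane (trivalent iodine; not isolated) | Cc1cc2c(c(OI(OC(C)=O)c3ccccc3)c1)[C@@H](C)CC[C@@H]2C(C)C | intermediate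
9 | (5R,8S)-4-[(5R,8S)-1-hydroxy-3,8-dimethyl-5-(propan-2-yl)-5,6,7,8-tetrahydronaphthalen-2-yl]-3,8-dimethyl-5-(propan-2-yl)-5,6,7,8-tetrahydronaphthalen-1(4H)-one (C4 not defined; not isolated) | CC(C)[C@H]1CC[C@H](C)C2=C1C(c3c(C)cc4c(c3O)[C@@H](C)CC[C@@H]4C(C)C)C(C)=CC2=O | intermediate
10 | (5R,5'R,8S,8'S)-3,3',8,8'-tetramethyl-5,5'-di(propan-2-yl)-5,5',6,6',7,7',8,8'-octahydro[2,4'-binaphthalene]-1,1'-diol | Cc1cc2c(c(O)c1-c1c(C)cc(O)c3c1[C@@H](C(C)C)CC[C@@H]3C)[C@@H](C)CC[C@@H]2C(C)C | target

## Step count and risks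

Total step count: 4 (3 if ketone 2 is bought instead of made). Longest linear sequence: 4 steps (1 → 2 → 5 → 7 → 10; compound 7 enters step 4 twice).

**Step 4 (highest risk).** The coupling can also give the 2,2'- and 4,4'-linked isomers, aryl ether and the para-quinone, and the bond formed is tetra-ortho-substituted; the wanted isomer may need chromatographic separation and recycling of 7. The fallback sets out from 7 and comes back at 10, and uses a preformed aryl cation equivalent so that both coupling sites are fixed in advance. NBS (MeCN, 0 °C) brominates 7 para to the hydroxyl to give (5R,8S)-4-bromo-3,8-dimethyl-5-(propan-2-yl)-5,6,7,8-tetrahydronaphthalen-1-ol F5. MeI/K2CO3 (acetone) gives (1S,4R)-5-bromo-8-methoxy-1,6-dimethyl-4-(propan-2-yl)-1,2,3,4-tetrahydronaphthalene F6. n-BuLi (THF, −78 °C) gives [(5S,8R)-4-methoxy-2,5-dimethyl-8-(propan-2-yl)-5,6,7,8-tetrahydronaphthalen-1-yl]lithium F7, which is trapped with B(OMe)3 and hydrolysed (aq HCl) to [(5S,8R)-4-methoxy-2,5-dimethyl-8-(propan-2-yl)-5,6,7,8-tetrahydronaphthalen-1-yl]boronic acid F8. Boron is exchanged for tetravalent lead (Pb(OAc)4, Hg(OAc)2 5 mol %, CHCl3, 40 °C) to give [(5S,8R)-4-methoxy-2,5-dimethyl-8-(propan-2-yl)-5,6,7,8-tetrahydronaphthalen-1-yl]lead triacetate F9. This arylates a second portion of 7 at its only free ortho carbon (pyridine, CHCl3, 40 °C; Pinhey arylation by ligand coupling on lead) to give (5R,5'R,8S,8'S)-1'-methoxy-3,3',8,8'-tetramethyl-5,5'-di(propan-2-yl)-5,5',6,6',7,7',8,8'-octahydro[2,4'-binaphthalen]-1-ol F10. BBr3 (CH2Cl2, −78 to 0 °C) then gives 10.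

**Step 3.** The enolised diketone can close through oxygen to a 2,2-dimethyl-dihydropyranone or suffer retro-Claisen cleavage, and the isopropyl centre could partly epimerise through the transient dienone. The fallback sets out from 5 and comes back at 7, and replaces the ionic closure by a pericyclic one under neutral conditions. TMSOTf (2.5 equiv)/Et3N (CH2Cl2, 0 °C) gives (3S,6R)-3-methyl-6-(propan-2-yl)-1-(trimethylsilyloxy)-2-[3-methyl-1-(trimethylsilyloxy)buta-1,3-dien-1-yl]cyclohex-1-ene F2. Heating in xylene at 140 °C effects thermal 6π-electrocyclisation to (5R,8S)-3,8-dimethyl-5-(propan-2-yl)-1,4a-bis(trimethylsilyloxy)-4,4a,5,6,7,8-hexahydronaphthalene F3. This loses Me3SiOH to give [(5R,8S)-3,8-dimethyl-5-(propan-2-yl)-5,6,7,8-tetrahydronaphthalen-1-yl]oxy(trimethyl)silane F4, and K2CO3/MeOH cleaves the silyl ether to 7.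

**Step 2.** O-acylation, double acylation or ketene formation from 3 can compete with C-acylation. The fallback sets out from 2 and comes back at 5, and makes the carbon–carbon bond by aldol addition, which cannot give an O-acyl product. Enolate 4 (LiN(i-Pr)2, THF, −78 °C) is treated with 3-methylbut-2-enal (CC(C)=CC=O) to give (3S,6R)-2-(1-hydroxy-3-methylbut-2-en-1-yl)-3-methyl-6-(propan-2-yl)cyclohexan-1-one F1. Dess–Martin periodinane (CH2Cl2, NaHCO3, rt) oxidises it to 5.

## Further compounds

F1 | step 2 | (3S,6R)-2-(1-hydroxy-3-methylbut-2-en-1-yl)-3-methyl-6-(propan-2-yl)cyclohexan-1-one | CC(C)[C@H]1CC[C@H](C)C(C(O)C=C(C)C)C1=O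
F2 | step 3 | (3S,6R)-3-methyl-6-(propan-2-yl)-1-(trimethylsilyloxy)-2-[3-methyl-1-(trimethylsilyloxy)buta-1,3-dien-1-yl]cyclohex-1-ene | CC(C)[C@H]1CC[C@H](C)C(C(O[Si](C)(C)C)=CC(C)=C)=C1O[Si](C)(C)C
F3 | step 3 | (5R,8S)-3,8-dimethyl-5-(propan-2-yl)-1,4a-bis(trimethylsilyloxy)-4,4a,5,6,7,8-hexahydronaphthalene (C4a not defined) | CC(C)[C@H]1CC[C@H](C)C2=C(O[Si](C)(C)C)C=C(C)CC12O[Si](C)(C)C
F4 | step 3 | [(5R,8S)-3,8-dimethyl-5-(propan-2-yl)-5,6,7,8-tetrahydronaphthalen-1-yl]oxy(trimethyl)silane | Cc1cc2c(c(O[Si](C)(C)C)c1)[C@@H](C)CC[C@@H]2C(C)C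
F5 | step 4 | (5R,8S)-4-bromo-3,8-dimethyl-5-(propan-2-yl)-5,6,7,8-tetrahydronaphthalen-1-ol | Brc1c(C)cc(O)c2c1[C@@H](C(C)C)CC[C@@H]2C
F6 | step 4 | (1S,4R)-5-bromo-8-methoxy-1,6-dimethyl-4-(propan-2-yl)-1,2,3,4-tetrahydronaphthalene | Brc1c(C)cc(OC)c2c1[C@@H](C(C)C)CC[C@@H]2C
F7 | step 4 | [(5S,8R)-4-methoxy-2,5-dimethyl-8-(propan-2-yl)-5,6,7,8-tetrahydronaphthalen-1-yl]lithium | [Li]c1c(C)cc(OC)c2c1[C@@H](C(C)C)CC[C@@H]2C
F8 | step 4 | [(5S,8R)-4-methoxy-2,5-dimethyl-8-(propan-2-yl)-5,6,7,8-tetrahydronaphthalen-1-yl]boronic acid | OB(O)c1c(C)cc(OC)c2c1[C@@H](C(C)C)CC[C@@H]2C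
F9 | step 4 | [(5S,8R)-4-methoxy-2,5-dimethyl-8-(propan-2-yl)-5,6,7,8-tetrahydronaphthalen-1-yl]lead triacetate | CC(=O)O[Pb](OC(C)=O)(OC(C)=O)c1c(C)cc(OC)c2c1[C@@H](C(C)C)CC[C@@H]2C
F10 | step 4 | (5R,5'R,8S,8'S)-1'-methoxy-3,3',8,8'-tetramethyl-5,5'-di(propan-2-yl)-5,5',6,6',7,7',8,8'-octahydro[2,4'-binaphthalen]-1-ol | Cc1cc2c(c(O)c1-c1c(C)cc(OC)c3c1[C@@H](C(C)C)CC[C@@H]3C)[C@@H](C)CC[C@@H]2C(C)C
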